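**Plan**
- Retrosynthesis: the CH2 bridge is cut first (its two C–C bonds, to the ring CH of the triketone and to C6 of the chromene), giving isobutyrylfilicinic acid, a one-carbon iminium unit and 5,7-dihydroxy-8-isobutyryl-2,2-dimethyl-2H-chromene. In the chromene the ring O1–C8a bond and the neighbouring C8–acyl bond are then cut together.
- Enabling feature: on the benzene ring of the benzopyran, the pyran oxygen (on C8a) and the isobutyryl group (on C8) are ortho neighbours and C7 carries oxygen. C8/C8a can therefore be an aryne: the cis C3=C4 alkene delivers a tertiary alkoxide to C8a, and the C7 alkoxy group places the carbanion on C8, where it is acylated.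
- Forward, chromene half: 5-fluororesorcinol, bis-MOM ether, Br and I placed on either side of F, Sonogashira at C–I, Lindlar reduction, aryne cascade (pyran ring closes and the acyl group enters), MOM removal.
- Forward, triketone half and union: phloroglucinol, acylation, geminal C-methylation (dearomatised ring), then a Mannich-type methylene bridging joins the halves.
- Stereochemistry: the target has no stereocentre. The one stereo element, the Z alkene needed for ring closure, comes from syn semi-hydrogenation and ends as the ring C3=C4 bond.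

Key step: step 6

Remark: benzopyran atoms are numbered O1, C2, C3, C4, C4a, C5–C8, C8a; the triketone half is drawn in the enol form of the target SMILES (tautomers interconvert); 1, 5, 8, 15 and 16 are taken as purchased.

**Step 1**
Reactants: 1 5-fluororesorcinol
Product: 2 1-fluoro-3,5-bis(methoxymethoxy)benzene
Conditions: NaH (2.4 equiv), MOMCl (2.4 equiv), DMF, 0 °C → rt
Reagents that add atoms: chloromethyl methyl ether (MOMCl), COCCl
Why: Williamson-type O-alkylation of both sodium phenoxides; MOM ethers survive organolithiums and palladium catalysis and leave later under mild acid.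

**Step 2**
Reactants: 2 1-fluoro-3,5-bis(methoxymethoxy)benzene
Product: 3 2-bromo-1-fluoro-3,5-bis(methoxymethoxy)benzene
Conditions: NBS (1.0 equiv), MeCN, 0 °C → rt
Reagents that add atoms: N-bromosuccinimide, O=C1CCC(=O)N1Br
Why: Electrophilic aromatic bromination; as with other 5-substituted resorcinol diethers the electrophile should enter para to one alkoxy group (ortho to F) rather than at the doubly flanked carbon between the two alkoxy groups, and one equivalent at 0 °C should stop at the monobromide.

**Step 3**
Reactants: 3 2-bromo-1-fluoro-3,5-bis(methoxymethoxy)benzene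
Product: 4 2-bromo-3-fluoro-4-iodo-1,5-bis(methoxymethoxy)benzene
Conditions: NIS (1.15 equiv), MeCN, 60 °C, dark
Reagents that add atoms: N-iodosuccinimide, O=C1CCC(=O)N1I
Why: Second electrophilic halogenation at the remaining carbon that is para to an alkoxy group (the 4,6-pattern of resorcinol diethers), so that F becomes flanked by Br on one side and I on the other.

**Step 4**
Reactants: 4 2-bromo-3-fluoro-4-iodo-1,5-bis(methoxymethoxy)benzene; 5 2-methylbut-3-yn-2-ol
Product: 6 4-[3-bromo-2-fluoro-4,6-bis(methoxymethoxy)phenyl]-2-methylbut-3-yn-2-ol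
Conditions: PdCl2(PPh3)2 (3 mol %), CuI (5 mol %), Et3N, THF, 45 °C
Reagents that add atoms: none
Why: Sonogashira coupling; oxidative addition of zerovalent palladium to C–I is far faster than to C–Br and C–F is inert, so only the iodide should be exchanged.

**Step 5**
Reactants: 6 4-[3-bromo-2-fluoro-4,6-bis(methoxymethoxy)phenyl]-2-methylbut-3-yn-2-ol
Product: 7 (Z)-4-[3-bromo-2-fluoro-4,6-bis(methoxymethoxy)phenyl]-2-methylbut-3-en-2-ol
Conditions: H2 (1 atm), Pd/CaCO3 poisoned with Pb(OAc)2 (Lindlar catalyst), quinoline, EtOAc, rt
Reagents that add atoms: none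
Why: Lindlar semi-hydrogenation delivers H2 syn and sets the Z alkene; aryl bromide, aryl fluoride and MOM ethers should survive the neutral conditions.

**Step 6**
Reactants: 7 (Z)-4-[3-bromo-2-fluoro-4,6-bis(methoxymethoxy)phenyl]-2-methylbut-3-en-2-ol; 8 N-methoxy-N,2-dimethylpropanamide
Product: 13 1-[5,7-bis(methoxymethoxy)-2,2-dimethyl-2H-chromen-8-yl]-2-methylpropan-1-one, via dilithio aryl fluoride 9 (not isolated), via aryne alkoxide 10 (not isolated), via 8-lithiochromene 11 (not isolated), via tetrahedral lithium adduct 12 (not isolated)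
Conditions: t-BuLi (3.1 equiv), THF (0.02 M), −78 °C; then −78 → 0 °C; then 8 (1.5 equiv), −78 °C → rt; then H2O
Reagents that add atoms: none
Why: The first equivalent of t-BuLi makes the lithium alkoxide, the second exchanges bromine for lithium and the third destroys t-BuBr, giving the 2-fluoroaryllithium 9; on warming this loses LiF to the 3-alkoxy aryne 10 (C8≡C8a), the tertiary alkoxide held cis by the Z alkene adds to C8a to form the O1–C8a bond, and the C8 aryllithium 11 is acylated by the Weinreb amide 8 through the chelated adduct 12, which releases the ketone only on aqueous quench. The closest known reaction type is the anionic aryne cyclisation of a tethered heteroatom nucleophile followed by electrophilic trapping of the ortho-aryllithium. The pyran ring closes in the 6-exo-dig mode onto the in-plane aryne bond. No stereocentre is formed, and the Z alkene of 7 becomes the endocyclic C3=C4 bond. Regioselectivity in the addition to the unsymmetrical aryne is secured twice: only attack at C8a can close a six-membered ring, and the inductively withdrawing OMOM group on C7 beside the triple bond polarises the aryne so that the nucleophile adds at the distal carbon C8a and the carbanion develops on C8 next to oxygen. A single acyl group at C8 (none at C6) should follow from the defined position of lithium, the absence of any amine that could shuttle protons, and the stability of the N-methoxy-N-methyl adduct; high dilution should disfavour addition of 9 to 10 between molecules.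

**Step 7**
Reactants: 13 1-[5,7-bis(methoxymethoxy)-2,2-dimethyl-2H-chromen-8-yl]-2-methylpropan-1-one
Product: 14 1-(5,7-dihydroxy-2,2-dimethyl-2H-chromen-8-yl)-2-methylpropan-1-one
Conditions: HCl (3 M aq, cat.), MeOH, 45 °C
Reagents that add atoms: none
Why: Acid-catalysed acetal exchange transfers both methoxymethyl groups to methanol; 2,2-dimethylchromenes are expected to tolerate dilute methanolic HCl.

**Step 8**
Reactants: 15 phloroglucinol; 16 2-methylpropanoyl chloride (isobutyryl chloride)
Product: 17 2-methyl-1-(2,4,6-trihydroxyphenyl)propan-1-one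
Conditions: AlCl3 (4 equiv), PhNO2/CH2Cl2, 0 → 60 °C; then aq. HCl
Reagents that add atoms: none
Why: Friedel–Crafts acylation of the strongly activated triphenol; the first chelated acyl group deactivates the ring and should hold the reaction at monoacylation.

**Step 9**
Reactants: 17 2-methyl-1-(2,4,6-trihydroxyphenyl)propan-1-one
Product: 18 3,5-dihydroxy-6,6-dimethyl-2-(2-methylpropanoyl)cyclohexa-2,4-dien-1-one (isobutyrylfilicinic acid)
Conditions: NaOMe (3 equiv), MeI (2.5 equiv), MeOH, 0 °C → rt
Reagents that add atoms: iodomethane, CI
Why: Dearomatising geminal C-methylation of the acylphloroglucinol polyanion, the established entry to acylfilicinic acids; the mono-C-methyl enolate is methylated again at the same carbon, and mono- and trimethyl congeners are removed by chromatography.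

**Step 10**
Reactants: 18 3,5-dihydroxy-6,6-dimethyl-2-(2-methylpropanoyl)cyclohexa-2,4-dien-1-one; 14 1-(5,7-dihydroxy-2,2-dimethyl-2H-chromen-8-yl)-2-methylpropan-1-one
Product: 20 uliginosin B, via Mannich base 19 (not isolated)
Conditions: Me2N=CH2+ I− (1.0 equiv), NaOAc (1.1 equiv), MeCN, 0 °C → rt; then 14 (1.0 equiv), 70 °C
Reagents that add atoms: N,N-dimethylmethylideneammonium iodide (Eschenmoser's salt), C=[N+](C)C.[I-]
Why: Mannich aminomethylation at the only ring CH of the triketone enol gives 19, which on heating loses dimethylamine (E1cB) to a methylene trione that is captured in a Friedel–Crafts-type Michael addition by C6 of 14, its only free nucleophilic carbon.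

**Compound list**
1 | 5-fluororesorcinol (5-fluorobenzene-1,3-diol) | Oc1cc(O)cc(F)c1 | starting material
2 | 1-fluoro-3,5-bis(methoxymethoxy)benzene | COCOc1cc(F)cc(OCOC)c1 | intermediate
3 | 2-bromo-1-fluoro-3,5-bis(methoxymethoxy)benzene | COCOc1cc(F)c(Br)c(OCOC)c1 | intermediate
4 | 2-bromo-3-fluoro-4-iodo-1,5-bis(methoxymethoxy)benzene | COCOc1cc(OCOC)c(I)c(F)c1Br | intermediate
5 | 2-methylbut-3-yn-2-ol | CC(C)(O)C#C | starting material
6 | 4-[3-bromo-2-fluoro-4,6-bis(methoxymethoxy)phenyl]-2-methylbut-3-yn-2-ol | CC(C)(O)C#Cc1c(F)c(Br)c(OCOC)cc1OCOC | intermediate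
7 | (Z)-4-[3-bromo-2-fluoro-4,6-bis(methoxymethoxy)phenyl]-2-methylbut-3-en-2-ol | CC(C)(O)/C=C\c1c(F)c(Br)c(OCOC)cc1OCOC | intermediate
8 | N-methoxy-N,2-dimethylpropanamide | CC(C)C(=O)N(C)OC | starting material
9 | lithium (Z)-4-[2-fluoro-3-lithio-4,6-bis(methoxymethoxy)phenyl]-2-methylbut-3-en-2-olate | [Li]OC(C)(C)/C=C\c1c(F)c([Li])c(OCOC)cc1OCOC | intermediate
10 | lithium (Z)-4-[4,6-bis(methoxymethoxy)-2,3-didehydrophenyl]-2-methylbut-3-en-2-olate (aryne) | [Li]OC(C)(C)/C=C\C1=C(OCOC)C=C(OCOC)C#C1 | intermediate
11 | 8-lithio-5,7-bis(methoxymethoxy)-2,2-dimethyl-2H-chromene | [Li]c1c(OCOC)cc(OCOC)c2C=CC(C)(C)Oc12 | intermediate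
12 | lithium 1-[5,7-bis(methoxymethoxy)-2,2-dimethyl-2H-chromen-8-yl]-1-[methoxy(methyl)amino]-2-methylpropan-1-olate | CC(C)C(O[Li])(N(C)OC)c1c(OCOC)cc(OCOC)c2C=CC(C)(C)Oc12 | intermediate
13 | 1-[5,7-bis(methoxymethoxy)-2,2-dimethyl-2H-chromen-8-yl]-2-methylpropan-1-one | CC(C)C(=O)c1c(OCOC)cc(OCOC)c2C=CC(C)(C)Oc12 | intermediate
14 | 1-(5,7-dihydroxy-2,2-dimethyl-2H-chromen-8-yl)-2-methylpropan-1-one | CC(C)C(=O)c1c(O)cc(O)c2C=CC(C)(C)Oc12 | intermediate
15 | phloroglucinol (benzene-1,3,5-triol) | Oc1cc(O)cc(O)c1 | starting material
16 | 2-methylpropanoyl chloride | CC(C)C(Cl)=O | starting material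
17 | 2-methyl-1-(2,4,6-trihydroxyphenyl)propan-1-one | CC(C)C(=O)c1c(O)cc(O)cc1O | intermediate
18 | 3,5-dihydroxy-6,6-dimethyl-2-(2-methylpropanoyl)cyclohexa-2,4-dien-1-one | CC(C)C(=O)C1=C(O)C=C(O)C(C)(C)C1=O | intermediate
19 | 4-[(dimethylamino)methyl]-3,5-dihydroxy-6,6-dimethyl-2-(2-methylpropanoyl)cyclohexa-2,4-dien-1-one | CC(C)C(=O)C1=C(O)C(CN(C)C)=C(O)C(C)(C)C1=O | intermediate
20 | uliginosin B | CC(C)C(=O)C1=C(O)C(Cc2c(O)c3c(c(C(=O)C(C)C)c2O)OC(C)(C)C=C3)=C(O)C(C)(C)C1=O | target

**Totals**
Total step count: 10. Longest linear sequence: 8 steps (steps 1 to 7, then step 10).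

**Steps most likely to fail**

1. Step 6. The aryne may be consumed by addition of aryllithium 9 from another molecule before the alkoxide closes the ring, the aryllithium 11 may be protonated early, or acyl transfer to the hindered di-ortho-alkoxy aryllithium may stall. The fallback sets out from 17 and uses the known condensation–electrocyclisation route to chromenes. Heating 17 with 3-methylbut-2-enal (CC(C)=CC=O) and ethylenediammonium diacetate in toluene should give, by Knoevenagel-type condensation at a free ring carbon, the vinylogous ortho-quinone methide 3,5-dihydroxy-6-(3-methylbut-2-en-1-ylidene)-2-(2-methylpropanoyl)cyclohexa-2,4-dien-1-one F1. F1 closes by oxa-6π electrocyclisation through the carbonyl oxygen next to the acyl-bearing carbon and comes back to the route at 14. The isomer closed through the other oxygen would have to be separated.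

2. Step 10. The methylene trione may be captured too slowly by the acyl-deactivated ring of 14, and the bridge may redistribute by retro-Michael and re-addition to give symmetrical dimers. The fallback reverses the roles of the halves and sets out from 14. Aminomethylation of 14 with Me2N=CH2+ I− at C6 should give the Mannich base 1-{6-[(dimethylamino)methyl]-5,7-dihydroxy-2,2-dimethyl-2H-chromen-8-yl}-2-methylpropan-1-one F2. Heating F2 with 18 in dioxane should expel dimethylamine to give the ortho-quinone methide of the chromene half, which the far more nucleophilic enol carbon of 18 captures, coming back to the route at 20.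

3. Step 9. Methylation may spread over mono-, vicinal di-, tri- and O-methyl products instead of stopping at the geminal dimethyl compound. The fallback sets out from 15 and blocks two ring carbons first. Double acetylation of 15 (Ac2O, BF3·OEt2) should give 1,1'-(2,4,6-trihydroxy-1,3-phenylene)diethanone F3, which has one free ring carbon only. MeI/NaOMe then gives 2,4-diacetyl-3,5-dihydroxy-6,6-dimethylcyclohexa-2,4-dien-1-one F4. Hot aqueous H2SO4 removes both acetyl groups (retro-Claisen) to give filicinic acid, 3,5-dihydroxy-4,4-dimethylcyclohexa-2,5-dien-1-one F5. Friedel–Crafts C-acylation of F5 with 16 and AlCl3 comes back to the route at 18.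

**Further compounds**
F1 | step 6 | 3,5-dihydroxy-6-(3-methylbut-2-en-1-ylidene)-2-(2-methylpropanoyl)cyclohexa-2,4-dien-1-one | CC(C)C(=O)C1=C(O)C=C(O)C(=CC=C(C)C)C1=O
F2 | step 10 | 1-{6-[(dimethylamino)methyl]-5,7-dihydroxy-2,2-dimethyl-2H-chromen-8-yl}-2-methylpropan-1-one | CC(C)C(=O)c1c(O)c(CN(C)C)c(O)c2C=CC(C)(C)Oc12
F3 | step 9 | 1,1'-(2,4,6-trihydroxy-1,3-phenylene)diethanone | CC(=O)c1c(O)cc(O)c(C(C)=O)c1O
F4 | step 9 | 2,4-diacetyl-3,5-dihydroxy-6,6-dimethylcyclohexa-2,4-dien-1-one | CC(=O)C1=C(O)C(C(C)=O)=C(O)C(C)(C)C1=O
F5 | step 9 | 3,5-dihydroxy-4,4-dimethylcyclohexa-2,5-dien-1-one (filicinic acid) | CC1(C)C(O)=CC(=O)C=C1O
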